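The cyclopentane (C1–C5, daucane numbering, defined below) is drawn out of a cyclohexane that still holds C6. An enantioselective Diels–Alder reaction builds this ring (C1–C6) with quaternary C1, C2 and a C4=C5 alkene. Dihydroxylation then gives the C4 carbinol and, after mesylation, an equatorial leaving group on C5 beside the C6 carbinol. In the key step C1 migrates from C6 to C5 (semipinacol ring contraction). The six-membered ring becomes the five-membered one, C5 is set by inversion, and C6 is expelled as the aldehyde on which the cycloheptene is then built (methallylation, ring-closing metathesis). The step exploits the C4(OH)–C5(H)–C6(O) array next to quaternary C1.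

Key step: step 11

**Numbering used in all names:**
- C1 = quaternary C(CH3), C2 = CH(OAc), C3 = CH2, C4 = C(OH)(iPr), C5 = ring-fusion CH.
- C6 = CH(OAng), C7 = CH2, C8 = C(CH3)=, C9 = =CH, C10 = CH(OBz).
- β is the face of the C1 methyl group; α is the face of H-5.

**Assumptions:**
- Compounds 1, 4 and 18 are purchasable.
- The sense of induction in step 4 follows the usual formyl C–H···O binding model for 2-substituted enals. If the antipode were formed, the (R)-catalyst would be used.

Step 1
Reactants: 1 3,4-dimethylpent-1-yn-3-ol (racemic)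
Product: 2 3,4-dimethylpent-2-enal (E/Z mixture)
Conditions: (Ph3SiO)3VO (2 mol%), Ph3SiOH (10 mol%), xylene, 140 °C
Reagents that add atoms: none
Why: Vanadate-catalysed Meyer–Schuster rearrangement (1,3-oxygen shift of a tertiary ethynyl carbinol) should give the enal rather than the acid-type enone, and the E/Z ratio does not matter because this double bond disappears in step 2.

Step 2
Reactants: 2 3,4-dimethylpent-2-enal
Product: 3 (E)-1-(tert-butyldimethylsilyloxy)-3-isopropylbuta-1,3-diene
Conditions: TBSOTf, Et3N, Et2O, 0 °C
Reagents that add atoms: TBSOTf CC(C)(C)[Si](C)(C)OS(=O)(=O)C(F)(F)F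
Why: Vinylogous silyl enol ether formation (O-silylation, then γ-deprotonation) should take the proton of the unhindered γ-methyl group rather than the isopropyl methine and give the E enol ether.

Step 3
Reactants: 4 2,4-dimethylfuran
Product: 5 (Z)-2-methyl-4-oxopent-2-enal
Conditions: dimethyldioxirane, acetone, −40 → 0 °C, solution used directly
Reagents that add atoms: dimethyldioxirane CC1(C)OO1
Why: Oxidative furan ring opening with a neutral oxygen donor should give the cis-4-oxoenal, whose Z geometry (CHO cis to acetyl) is inherited from the ring.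

Step 4
Reactants: 3 (E)-1-(tert-butyldimethylsilyloxy)-3-isopropylbuta-1,3-diene; 5 (Z)-2-methyl-4-oxopent-2-enal
Product: 6 2α-acetyl-6α-(TBS-oxy)-4-isopropyl-1β-methylcyclohex-4-ene-1α-carbaldehyde
Conditions: (S)-proline-derived B-o-tolyl oxazaborolidine·Tf2NH (15 mol%), CH2Cl2, −78 °C
Reagents that add atoms: none
Why: Catalytic enantioselective Diels–Alder reaction of a 2-substituted enal: the formyl-bound catalyst makes C2 the electrophilic terminus, so the CH2 end of 3 bonds to C2 and the oxygenated end to C1 (ortho/para rule); endo approach of both carbonyl groups together with the Z geometry places CHO, Ac and OTBS on one face (C1, C2, C6), and catalyst shielding sets the absolute sense.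

Step 5
Reactants: 6 Diels–Alder adduct
Product: 7 (10S)-allylic alcohol (1α-[(S)-1-hydroxyallyl] analogue of 6)
Conditions: divinylzinc (1.5 equiv), (−)-MIB (3-exo-morpholinoisoborneol, 10 mol%), toluene, 0 °C; H2O
Reagents that add atoms: divinylzinc C=C[Zn]C=C
Why: Amino-alcohol-catalysed asymmetric vinylzinc addition touches only the non-enolisable aldehyde (the methyl ketone is inert to organozinc), and the ligand sets C10 as S by reagent control, in the same facial sense as dialkylzinc additions with this ligand class.

Step 6
Reactants: 7 (10S)-allylic alcohol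
Product: 8 C10 benzoate
Conditions: BzCl, pyridine, DMAP (cat.), CH2Cl2, 0 °C → rt
Reagents that add atoms: benzoyl chloride O=C(Cl)c1ccccc1
Why: Nucleophile-catalysed O-acylation installs the final benzoate without touching a stereocenter and drains any cyclic hemiketal form of 7 through the open hydroxy ketone.

Step 7
Reactants: 8 C10 benzoate
Product: 9 4β,5β-diol
Conditions: OsO4 (5 mol%), NMO (1.1 equiv), acetone–H2O, 0 °C
Reagents that add atoms: N-methylmorpholine N-oxide C[N+]1([O-])CCOCC1; water O
Why: Catalytic syn-dihydroxylation should choose the electron-rich trisubstituted C4=C5 bond over the vinyl group (monosubstituted, neopentyl, deactivated by the allylic benzoate) and add on the β face, anti to the allylic OTBS group and to the axial C10 chain, which sets C4 and the temporary C5 carbinol.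

Step 8
Reactants: 9 4β,5β-diol
Product: 10 C5 mesylate
Conditions: MsCl, Et3N, CH2Cl2, −10 °C
Reagents that add atoms: methanesulfonyl chloride CS(=O)(=O)Cl
Why: Sulfonylation via sulfene takes the equatorial secondary C5 hydroxyl and leaves the tertiary C4 hydroxyl, which is cis to C5–O and therefore cannot close an epoxide.

Step 9
Reactants: 10 C5 mesylate
Product: 11 C2 acetate
Conditions: mCPBA (3 equiv), CH2Cl2, rt
Reagents that add atoms: mCPBA O=C(OO)c1cccc(Cl)c1
Why: Baeyer–Villiger oxidation of the methyl ketone, in which the secondary C2 migrates in preference to methyl and with retention, turns the acetyl group directly into the 2α-acetate; the only alkene left is the deactivated vinyl group.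

Step 10
Reactants: 11 C2 acetate
Product: 12 6α-hydroxy 5β-mesylate
Conditions: HF·pyridine, THF, 0 °C → rt
Reagents that add atoms: none
Why: Acidic fluoride desilylation frees the C6 hydroxyl without forming an alkoxide, so esters and mesylate stay in place and no stereocenter is touched.

Step 11
Reactants: 12 6α-hydroxy 5β-mesylate
Product: 14 cyclopentanecarbaldehyde (C6 = CHO on C5), via bis(chloroethylaluminium) alkoxide 13 (not isolated)
Conditions: Et2AlCl (2.5 equiv), CH2Cl2, −78 → −30 °C; aq. potassium sodium tartrate
Reagents that add atoms: none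
Why: Et2AlCl turns both hydroxyls of 12 into aluminium alkoxides (13) and binds the sulfonate, and the C6–C1 σ bond, antiperiplanar to the equatorial C5–OMs bond in the only populated chair (iPr, CH3, OAc, OMs and O-6 equatorial; C10 chain and O-4 axial), shifts to C5 as mesylate leaves while C6 becomes the formyl carbon. The closest known type is the organoaluminium-promoted pinacol-type (semipinacol) rearrangement of β-mesyloxy alcohols, in the ring-contracting form that converts cyclohexane-1,2-diol monosulfonates into cyclopentanecarbaldehydes. The ring C1–C5 closes by a suprafacial 1,2-alkyl shift through a three-centre transition state, not by an exo or endo cyclisation. C5 is set by inversion (C1 enters anti to the leaving group, so H-5 ends trans to the C1 methyl), C1 migrates with retention, and C2, C4 and C10 are not touched. The step needs C1 migration from C6 to win over C3 migration from the C4 carbinol, hydride shift and epoxide closure: the quaternary C1 is a far better migrating group than the C3 methylene, H-6 and both oxygens are gauche to the C5–OMs bond, and the ring flip needed for an epoxide would put five groups axial. The non-basic medium should keep acetate and benzoate in place and spare the β-hydroxy aldehyde 14 from epimerisation, and 14 is used at once.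

Step 12
Reactants: 14 cyclopentanecarbaldehyde
Product: 16 (6S)-homoallylic alcohol (4,6-diol), via diisopinocampheylborinate 15 (not isolated)
Conditions: (−)-B-(2-methylallyl)diisopinocampheylborane (from (+)-α-pinene, preformed, salt-free), Et2O, −78 °C; then NaBO3·4H2O, THF–H2O
Reagents that add atoms: (−)-B-(2-methylallyl)diisopinocampheylborane C=C(C)CB([C@@H]1C[C@@H]2C[C@H]([C@H]1C)C2(C)C)[C@@H]1C[C@@H]2C[C@H]([C@H]1C)C2(C)C
Why: Asymmetric allylboration through a closed chair transition state adds C7–C8 under neutral conditions and sets C6 as S by reagent control, in the same sense as for other α-branched aldehydes with this borane.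

Step 13
Reactants: 16 (6S)-homoallylic alcohol
Product: 17 bicyclic 6α-alcohol (hydroazulene core)
Conditions: second-generation Ru–NHC isopropoxybenzylidene metathesis catalyst (10 mol%), toluene (2 mM), 80 °C
Reagents that add atoms: none
Why: Ring-closing metathesis of the vinyl and 2-methylallyl groups, held trans on C1 and C5, forms the trisubstituted C8=C9 bond of the trans-fused cycloheptene without touching a stereocenter.

Step 14
Reactants: 17 bicyclic 6α-alcohol; 18 angelic acid
Product: 20 target CNP0248576.1, via angelic 2,4,6-trichlorobenzoic anhydride 19 (not isolated)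
Conditions: 18, 2,4,6-trichlorobenzoyl chloride, Et3N, toluene, rt; then 17, 80 °C (no DMAP)
Reagents that add atoms: none
Why: Yamaguchi-type mixed-anhydride esterification without a nucleophilic catalyst acylates the only secondary hydroxyl (the tertiary C4 hydroxyl is inert) and avoids Z→E isomerisation of the angelate.

**Compound list**
1 | 3,4-dimethylpent-1-yn-3-ol (racemic) | C#CC(C)(O)C(C)C | starting material
2 | 3,4-dimethylpent-2-enal (E/Z mixture) | CC(C)C(C)=CC=O | intermediate
3 | (E)-1-(tert-butyldimethylsilyloxy)-3-isopropylbuta-1,3-diene | C=C(C(C)C)/C=C/O[Si](C)(C)C(C)(C)C | intermediate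
4 | 2,4-dimethylfuran | Cc1cc(C)co1 | starting material
5 | (Z)-2-methyl-4-oxopent-2-enal | CC(=O)/C=C(/C)C=O | intermediate
6 | Diels–Alder adduct (CHO, Ac and OTBS all cis, α) | CC(C)(C)[Si](C)(C)O[C@@H]1C=C(C(C)C)C[C@H](C(C)=O)[C@]1(C)C=O | intermediate
7 | (10S)-allylic alcohol | CC(C)(C)[Si](C)(C)O[C@@H]1C=C(C(C)C)C[C@H](C(C)=O)[C@]1(C)[C@@H](O)C=C | intermediate
8 | C10 benzoate | CC(C)(C)[Si](C)(C)O[C@@H]1C=C(C(C)C)C[C@H](C(C)=O)[C@]1(C)[C@@H](OC(=O)c2ccccc2)C=C | intermediate
9 | 4β,5β-diol | CC(C)(C)[Si](C)(C)O[C@@H]1[C@@H](O)[C@](O)(C(C)C)C[C@H](C(C)=O)[C@]1(C)[C@@H](OC(=O)c2ccccc2)C=C | intermediate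
10 | C5 mesylate | CC(C)(C)[Si](C)(C)O[C@@H]1[C@@H](OS(C)(=O)=O)[C@](O)(C(C)C)C[C@H](C(C)=O)[C@]1(C)[C@@H](OC(=O)c2ccccc2)C=C | intermediate
11 | C2 acetate | CC(C)(C)[Si](C)(C)O[C@@H]1[C@@H](OS(C)(=O)=O)[C@](O)(C(C)C)C[C@H](OC(C)=O)[C@]1(C)[C@@H](OC(=O)c2ccccc2)C=C | intermediate
12 | 6α-hydroxy 5β-mesylate | O[C@@H]1[C@@H](OS(C)(=O)=O)[C@](O)(C(C)C)C[C@H](OC(C)=O)[C@]1(C)[C@@H](OC(=O)c2ccccc2)C=C | intermediate
13 | bis(chloroethylaluminium) alkoxide of 12 (not isolated) | CC[Al](Cl)O[C@@H]1[C@@H](OS(C)(=O)=O)[C@](O[Al](Cl)CC)(C(C)C)C[C@H](OC(C)=O)[C@]1(C)[C@@H](OC(=O)c2ccccc2)C=C | intermediate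
14 | cyclopentanecarbaldehyde | O=C[C@@H]1[C@@](C)([C@@H](OC(=O)c2ccccc2)C=C)[C@@H](OC(C)=O)C[C@@]1(O)C(C)C | intermediate
15 | diisopinocampheylborinate of 16 (not isolated) | C=C(C)C[C@H](OB([C@@H]1C[C@@H]2C[C@H]([C@H]1C)C2(C)C)[C@@H]1C[C@@H]2C[C@H]([C@H]1C)C2(C)C)[C@@H]1[C@@](C)([C@@H](OC(=O)c2ccccc2)C=C)[C@@H](OC(C)=O)C[C@@]1(O)C(C)C | intermediate
16 | (6S)-homoallylic alcohol (4,6-diol) | C=C(C)C[C@H](O)[C@@H]1[C@@](C)([C@@H](OC(=O)c2ccccc2)C=C)[C@@H](OC(C)=O)C[C@@]1(O)C(C)C | intermediate
17 | bicyclic 6α-alcohol | O[C@H]1CC(C)=C[C@H](OC(=O)c2ccccc2)[C@@]2(C)[C@@H](OC(C)=O)C[C@@](O)(C(C)C)[C@H]12 | intermediate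
18 | angelic acid | C/C=C(/C)C(=O)O | starting material
19 | angelic 2,4,6-trichlorobenzoic anhydride (not isolated) | C/C=C(/C)C(=O)OC(=O)c1c(Cl)cc(Cl)cc1Cl | intermediate
20 | CNP0248576.1 | C/C=C(/C)C(=O)O[C@H]1CC(C)=C[C@H](OC(=O)c2ccccc2)[C@@]2(C)[C@@H](OC(C)=O)C[C@@](O)(C(C)C)[C@H]12 | target

Total step count: 14. Longest linear sequence: 13 (steps 1, 2, 4–14).

**Steps most likely to fail**

**Step 4.** The strongly acidic catalyst may isomerise the Z dienophile to the E form before cycloaddition. The diene may attack the formyl C=O instead (hetero-cycloaddition or vinylogous aldol pathway). Facial selectivity may also be poor. The fallback sets out from 3 and 5 and comes back at 7.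
- The cycloaddition is run without any acid in toluene at 25–40 °C, where the doubly activated cis-oxoenal should still react endo and with the same orientation.
- This gives 6 together with its enantiomer ent-6 F1.
- The mixture is carried into the reagent-controlled vinylation of step 5.
- That step turns 6 into 7 and F1 into the diastereomeric (10S)-allylic alcohol F2, which is removed by chromatography.

**Step 11.** Migration of C3 from the C4 alkoxide, ionisation of the allylic benzoate by the Lewis acid, or retro-aldol or epimerisation of the β-hydroxy aldehyde may compete. The fallback sets out from 12 and comes back at 16, and it keeps the same C6→C5 shift.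
- The C6 hydroxyl is oxidised with a periodinane to the α-mesyloxy ketone F3.
- 2-Methylallylzinc bromide (inert to the esters) adds to the ketone to give the tertiary carbinol adduct F4.
- On warming, the zinc alkoxide of F4 undergoes the semibenzilic-type 1,2-shift of C1 to C5, because the C5–OMs bond stays antiperiplanar to C6–C1 whatever the configuration at C6. The product is the ring-contracted β-hydroxy ketone F5, a ketone rather than a labile aldehyde.
- Hydroxyl-directed reduction with Me4NBH(OAc)3 delivers hydride from the side of the C4 hydroxyl and gives 16.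

**Step 9.** Slow peracid attack on the hindered acetyl group may allow epoxidation of the vinyl group to catch up. The fallback sets out from 10 and comes back at 11.
- The vinyl group is masked by addition of bromine (pyridinium tribromide) as the 9,9a-dibromide F6.
- The ketone is then oxidised with the much stronger buffered trifluoroperacetic acid to the dibromo acetate F7.
- Zinc dust regenerates the alkene.

Further compounds
F1 | step 4 | ent-6 | CC(C)(C)[Si](C)(C)O[C@H]1C=C(C(C)C)C[C@@H](C(C)=O)[C@@]1(C)C=O
F2 | step 4 | (10S)-allylic alcohol derived from ent-6 (diastereomer of 7) | CC(C)(C)[Si](C)(C)O[C@H]1C=C(C(C)C)C[C@@H](C(C)=O)[C@@]1(C)[C@@H](O)C=C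
F3 | step 11 | α-mesyloxy ketone (C6 ketone of 12) | O=C1[C@@H](OS(C)(=O)=O)[C@](O)(C(C)C)C[C@H](OC(C)=O)[C@]1(C)[C@@H](OC(=O)c2ccccc2)C=C
F4 | step 11 | tertiary C6 carbinol from 2-methylallyl addition (C6 configuration open) | C=C(C)CC1(O)[C@@H](OS(C)(=O)=O)[C@](O)(C(C)C)C[C@H](OC(C)=O)[C@]1(C)[C@@H](OC(=O)c2ccccc2)C=C
F5 | step 11 | ring-contracted β-hydroxy ketone (C6 ketone of 16) | C=C(C)CC(=O)[C@@H]1[C@@](C)([C@@H](OC(=O)c2ccccc2)C=C)[C@@H](OC(C)=O)C[C@@]1(O)C(C)C
F6 | step 9 | dibromide of 10 | CC(C)(C)[Si](C)(C)O[C@@H]1[C@@H](OS(C)(=O)=O)[C@](O)(C(C)C)C[C@H](C(C)=O)[C@]1(C)[C@@H](OC(=O)c2ccccc2)C(Br)CBr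
F7 | step 9 | dibromide of 11 | CC(C)(C)[Si](C)(C)O[C@@H]1[C@@H](OS(C)(=O)=O)[C@](O)(C(C)C)C[C@H](OC(C)=O)[C@]1(C)[C@@H](OC(=O)c2ccccc2)C(Br)CBr
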